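(Readings and results were generated by integration on assumed constants; the scatter is artificial.)

The amounts come first: you charge free monomer and initiator, and you want to know how much free monomer is left, how much sits in chains, and over how many chains that is spread.

| setting | west | south-east | east | flask |
|---|---|---|---|---|
| free monomer | 0.15 M | 0.33 M | 0.22 M | 0.22 M |
| transfer agent | 0.066 M | 0.066 M | 0.066 M | 0.0660 M |
| initiator | 11 mM | 11 mM | 5.5 mM | 11 mM |
| remark | run made earlier | run made earlier | run made earlier |  |
| time |  |  |  | 3.0 min |

| run | time / min | monomer in chains / % | free monomer / % |
|---|---|---|---|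
| west | 0.667 | 37.1 | 25.8 |
| west | 1.33 | 38.9 | 7.1 |
| west | 2.00 | 39.8 | 3.5 |
| west | 2.50 | 40.9 | 2.0 |
| south-east | 0.333 | 25.9 | 46.5 |
| south-east | 0.833 | 34.3 | 19.1 |
| south-east | 1.50 | 35.7 | 8.8 |
| south-east | 2.50 | 37.7 | 2.8 |
| east | 0.333 | 15.9 | 53.3 |
| east | 0.833 | 23.6 | 24.3 |
| east | 1.50 | 27.0 | 9.4 |
| east | 2.50 | 28.6 | 0.5 |

(each reading ± 1 percentage point)

- the average divides the monomer in chains by the number of chains begun, living and dead together
- the earlier runs do not show the number of chains; that part of a forecast is a guess

* average number of monomer units in a chain (chains begun, living or dead) at 3.0 min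
* part of the free monomer that has reacted at 3.0 min

Work with the fraction left. The west and south-east runs bracket the flask in free monomer at the same initiator, and their last readings leave on average 2.40%. The south-east run falls from 8.8% to 2.8%, a decay constant of 1.15 min⁻¹. So for the flask at 3.0 min:

left ≈ 1.35%, c ≈ 98.7%

The last readings of those two runs put on average 39.3% of the charge in chains. You may object that this share is still growing. But the free monomer still there can add about 0.94 percentage points, which is the size of the scatter, so you keep it.

Now take the charge ratio, [free monomer]/[initiator] as charged, here 20.0. If each initiator begins one chain: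

dp ≈ charge ratio × share in chains = 7.86

The objection is that transfer agent might begin chains too, and the runs show no chain count, so this stays a guess. The west, south-east and east runs were each charged with 0.066 M of transfer agent, so comparing them gives no test of this, and you take initiator as the count as a guess.

The forecast differs on dp: 6, with c at 98.6%, on the ground that “Transfer adds chains, while poor efficiency removes them.”

The flask gives dp 7.72 and c 99.1%.

    free monomer → uncatalysed product (k = 0.0203 s⁻¹)
    free monomer + living end → monomer in chains + living end, rate k2*[living end]*[free monomer] (k = 2.51 M⁻¹ s⁻¹)
    free monomer + initiator → living end + monomer in chains (k = 3.56 M⁻¹ s⁻¹)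
    living end + transfer agent → dead chain (kL = 0.0505 M⁻¹ s⁻¹)
    2 living end → dead end (k = 3.05 M⁻¹ s⁻¹)

At 0.395 min in the flask, free monomer goes 1.9 times as fast to uncatalysed product as into chains, a selectivity factor. At 3.00 min the flask holds 60.4% uncatalysed product against 38.6% monomer in chains. The charge ratio times that share gives 7.72, beside the flask's 7.72. The neighbour charged with 0.088 M of free monomer holds 43.0% in chains, so its charge ratio gives 3.44, and its dp is 3.44.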